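**Plan**

Benzofuran numbering is used throughout: O1, C2 (aryl), C3 (methyl), C3a (allyl), C4, C5 (OMe), C6 (C=O), C7, C7a; ring A is the oxolane O1–C2–C3–C3a–C7a and ring B the carbocycle C3a–C4–C5–C6–C7–C7a.
Retrosynthesis: cut O–CH3 and C5–O (back to the C5-unsubstituted vinylogous ester), then C3a–C4 and C5–C6 of ring B (retro-Diels–Alder, with a temporary sulfonyl group on C5), then the C6–C7 bond and the C3a–allyl bond, and last C2–C3 (crotylation of the aryl aldehyde).
Enabling feature: ring B holds the enol ether C7=C7a between quaternary C3a and oxygenated C6, which is the cyclohexene left when a diene C3a=C7a–C7=C6 with oxygen on C7a and C6 takes up a two-carbon dienophile as C4–C5.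
Forward order: ring A is made first as a γ-lactone and turned into the siloxy diene, ring B is closed in one step, and the C5 methoxy group is installed last.
Stereochemistry: C2 and C3 come from a catalyst-controlled anti-crotylboration, C3a from approach of the dienophile anti to the C3 methyl group, and C5 from enolate hydroxylation anti to the pseudoaxial allyl group.

Key step: step 8

Remark: the sense of induction of (R)-TRIP in step 1 is assumed to be the one established for benzaldehyde (Re-face addition, (R)-carbinol); if the electron-rich aldehyde responds in the opposite sense, (S)-TRIP is used.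

**Route**

Step 1
Reactants: 1 3,4,5-trimethoxybenzaldehyde; 2 (E)-crotylboronic acid pinacol ester
Product: 4 (1R,2R)-2-methyl-1-(3,4,5-trimethoxyphenyl)but-3-en-1-ol, via borate ester 3 (not isolated)
Conditions: (R)-TRIP [(R)-3,3'-bis(2,4,6-triisopropylphenyl)-1,1'-binaphthyl-2,2'-diyl hydrogen phosphate] (5 mol%), toluene, 4 Å molecular sieves, −30 °C; aqueous work-up
Reagents that add atoms: (E)-crotylboronic acid pinacol ester 2, C/C=C/CB1OC(C)(C)C(C)(C)O1
Why: Chiral phosphoric acid-catalysed crotylboration runs through a closed chair transition state in which the (E)-crotyl geometry gives the anti (1R,2R) relationship while the catalyst selects the aldehyde face, so that C2 and C3 of the target are both set here.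

Step 2
Reactants: 4 (1R,2R)-2-methyl-1-(3,4,5-trimethoxyphenyl)but-3-en-1-ol
Product: 6 (1R,2R)-2-methyl-1-(3,4,5-trimethoxyphenyl)butane-1,4-diol, via alkylborane 5 (not isolated)
Conditions: 9-BBN (1.5 equiv), THF, 0 °C to rt; then 3 M NaOH, 30% H2O2, 0 °C
Reagents that add atoms: hydrogen peroxide, OO
Why: Anti-Markovnikov hydroboration–oxidation with the bulky 9-BBN turns the terminal vinyl group into the primary alcohol without touching either stereocentre.

Step 3
Reactants: 6 (1R,2R)-2-methyl-1-(3,4,5-trimethoxyphenyl)butane-1,4-diol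
Product: 8 (4R,5R)-4-methyl-5-(3,4,5-trimethoxyphenyl)oxolan-2-one, via lactol 7 (not isolated)
Conditions: TEMPO (10 mol%), PhI(OAc)2 (2.2 equiv), CH2Cl2, rt
Reagents that add atoms: none
Why: In this TEMPO/PhI(OAc)2 oxidative lactonisation the primary alcohol is oxidised faster than the benzylic one, the aldehyde is captured as lactol 7 and this is oxidised on to the trans γ-lactone.

Step 4
Reactants: 8 (4R,5R)-4-methyl-5-(3,4,5-trimethoxyphenyl)oxolan-2-one; 9 allyl bromide
Product: 11 (3R,4R,5R)-4-methyl-3-(prop-2-en-1-yl)-5-(3,4,5-trimethoxyphenyl)oxolan-2-one, via lithium enolate 10 (not isolated)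
Conditions: LiN(i-Pr)2 (1.1 equiv), THF, −78 °C; then allyl bromide, −78 to −40 °C
Reagents that add atoms: allyl bromide 9, C=CCBr
Why: Enolate alkylation of the γ-butyrolactone with allyl bromide occurs anti to the C4 methyl group, although this α-centre becomes sp2 in step 7 so that its configuration is of no consequence.

Step 5
Reactants: 11 (3R,4R,5R)-4-methyl-3-(prop-2-en-1-yl)-5-(3,4,5-trimethoxyphenyl)oxolan-2-one
Product: 12 (2R,3R,4R)-3-methyl-5-methylidene-4-(prop-2-en-1-yl)-2-(3,4,5-trimethoxyphenyl)oxolane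
Conditions: Cp2TiMe2 (2.5 equiv), toluene, 70 °C, dark; filtration through basic alumina
Reagents that add atoms: dimethyltitanocene Cp2TiMe2, C[Ti+2]C.c1cc[cH-]c1.c1cc[cH-]c1
Why: Petasis methylenation of a lactone carbonyl by Cp2Ti=CH2 generated thermally from Cp2TiMe2 is a standard non-basic route to exocyclic enol ethers and leaves the terminal alkene untouched.

Step 6
Reactants: 12 (2R,3R,4R)-3-methyl-5-methylidene-4-(prop-2-en-1-yl)-2-(3,4,5-trimethoxyphenyl)oxolane
Product: 14 (2E)-2-[(3R,4R,5R)-4-methyl-3-(prop-2-en-1-yl)-5-(3,4,5-trimethoxyphenyl)oxolan-2-ylidene]acetaldehyde, via iminium salt 13 (not isolated)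
Conditions: POCl3 (1.2 equiv), DMF (3 equiv), CH2Cl2, 0 °C to rt; then cold aq. NaOH
Reagents that add atoms: N,N-dimethylformamide, CN(C)C=O; water, O
Why: Vilsmeier–Haack formylation at the nucleophilic exocyclic carbon of the enol ether, as known for exo-glycals, gives the push–pull iminium salt 13, whose hydrolysis furnishes the β-alkoxy enal.

Step 7
Reactants: 14 (2E)-2-[(3R,4R,5R)-4-methyl-3-(prop-2-en-1-yl)-5-(3,4,5-trimethoxyphenyl)oxolan-2-ylidene]acetaldehyde
Product: 15 (2R,3R)-5-[(E)-2-(tert-butyldimethylsilyloxy)ethenyl]-3-methyl-4-(prop-2-en-1-yl)-2-(3,4,5-trimethoxyphenyl)-2,3-dihydrofuran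
Conditions: TBSOTf (1.3 equiv), Et3N (2.5 equiv), CH2Cl2, −78 to 0 °C; used after filtration through Et3N-deactivated silica
Reagents that add atoms: tert-butyldimethylsilyl trifluoromethanesulfonate, CC(C)(C)[Si](C)(C)OS(=O)(=O)C(F)(F)F
Why: O-Silylation of the vinylogous formate gives a siloxy-oxocarbenium ion that Et3N deprotonates at C3a, the only γ-hydrogen, which is a standard silyl dienol ether formation and should deliver the (E)-siloxy diene from the s-trans enal.

Step 8
Reactants: 15 (2R,3R)-5-[(E)-2-(tert-butyldimethylsilyloxy)ethenyl]-3-methyl-4-(prop-2-en-1-yl)-2-(3,4,5-trimethoxyphenyl)-2,3-dihydrofuran; 16 phenyl vinyl sulfone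
Product: 17 (2R,3R,3aR,5R,6S)-6-(tert-butyldimethylsilyloxy)-3-methyl-5-(phenylsulfonyl)-3a-(prop-2-en-1-yl)-2-(3,4,5-trimethoxyphenyl)-2,3,3a,4,5,6-hexahydro-1-benzofuran (endo adduct)
Conditions: 16 (3 equiv), toluene (2 M), BHT (cat.), 2,6-lutidine (0.1 equiv), 105 °C, sealed tube
Reagents that add atoms: phenyl vinyl sulfone 16, C=CS(=O)(=O)c1ccccc1
Why: The reaction is a thermal, concerted but asynchronous (4+2) cycloaddition of the doubly oxygen-activated diene C3a=C7a–C7=C6 with the electron-poor vinyl sulfone; the closest known reaction types are the Diels–Alder addition of 1-siloxy-3-alkoxy dienes to phenyl vinyl sulfone as an ethylene equivalent and that of 2-substituted 1-vinylcycloalkenes, which creates angular quaternary centres. Ring B closes as a six-membered carbocycle by intermolecular (4+2) cycloaddition, C3a–C4 and C5–C6 forming suprafacially on one face of the diene. C3a is set by the resident C3 stereocentre, the dienophile approaching the dihydrofuran face anti to the allylic methyl group so that the allyl group ends up cis to it; C6 follows from the (E) geometry of the siloxyvinyl unit and C5 from the endo orientation of the sulfonyl group, and both of these centres are erased later. The step needs regio- and facial selectivity: the oxygen donors on C7a and C6 make C3a the nucleophilic terminus, which therefore bonds to the unsubstituted CH2 of the sulfone, and the methyl group next to the reacting carbon shields one face. The inward allyl group on the fully substituted terminus disfavours the s-cis conformer, which is why a concentrated solution and heating are used, with a phenolic inhibitor and a trace of hindered base to protect the acid-labile diene.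

Step 9
Reactants: 17 the silyl ether adduct
Product: 18 (2R,3R,3aR,5R,6S)-3-methyl-5-(phenylsulfonyl)-3a-(prop-2-en-1-yl)-2-(3,4,5-trimethoxyphenyl)-2,3,3a,4,5,6-hexahydro-1-benzofuran-6-ol
Conditions: Bu4NF (1.5 equiv), AcOH (1.5 equiv), THF, 0 °C to rt
Reagents that add atoms: none
Why: Fluoride-mediated silyl ether cleavage buffered with acetic acid frees the allylic alcohol while avoiding base-induced β-elimination next to the sulfone and acid-induced ionisation of the enol ether.

Step 10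
Reactants: 18 the allylic alcohol
Product: 19 (2R,3R,3aR,5R)-3-methyl-5-(phenylsulfonyl)-3a-(prop-2-en-1-yl)-2-(3,4,5-trimethoxyphenyl)-3,3a,4,5-tetrahydro-1-benzofuran-6(2H)-one (either C5 epimer serves)
Conditions: Dess–Martin periodinane (1.5 equiv), NaHCO3, CH2Cl2, 0 °C to rt
Reagents that add atoms: none
Why: Dess–Martin oxidation of the allylic alcohol under bicarbonate buffering creates the C6 carbonyl of the vinylogous ester without acid that would open the enol ether.

Step 11
Reactants: 19 the β-keto sulfone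
Product: 21 (2R,3R,3aS)-3-methyl-3a-(prop-2-en-1-yl)-2-(3,4,5-trimethoxyphenyl)-3,3a,4,5-tetrahydro-1-benzofuran-6(2H)-one, via samarium enolate 20 (not isolated)
Conditions: SmI2 (2.5 equiv), THF–MeOH, −78 °C
Reagents that add atoms: none
Why: Reductive desulfonylation of a β-keto sulfone by SmI2 cleaves the C5–S bond to give enolate 20, which methanol protonates, and at −78 °C it should not reduce the vinylogous ester, the allyl group or the arene (the 3aS descriptor reflects a change of CIP priorities only).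

Step 12
Reactants: 21 the vinylogous ester
Product: 23 (2R,3R,3aR,5R)-5-hydroxy-3-methyl-3a-(prop-2-en-1-yl)-2-(3,4,5-trimethoxyphenyl)-3,3a,4,5-tetrahydro-1-benzofuran-6(2H)-one, via potassium enolate 22 (not isolated)
Conditions: KN(SiMe3)2 (1.1 equiv), THF, −78 °C; then (±)-3-phenyl-2-(phenylsulfonyl)oxaziridine, −78 °C; aq. NH4Cl
Reagents that add atoms: 3-phenyl-2-(phenylsulfonyl)oxaziridine (Davis oxaziridine), O=S(=O)(c1ccccc1)N1OC1c1ccccc1
Why: Kinetic α'-deprotonation can only occur at C5 because C3a carries no hydrogen, and Davis oxaziridine hydroxylation of enolate 22 should take place on the face anti to the pseudoaxial allyl group on C3a, which sets (5R).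

Step 13
Reactants: 23 the α-ketol
Product: 24 (2R,3R,3aR,5R)-5-methoxy-3-methyl-3a-(prop-2-en-1-yl)-2-(3,4,5-trimethoxyphenyl)-3,3a,4,5-tetrahydro-1-benzofuran-6(2H)-one (target)
Conditions: MeI (10 equiv), Ag2O (3 equiv), 4 Å molecular sieves, CH2Cl2, rt, dark
Reagents that add atoms: iodomethane, CI
Why: Purdie methylation with MeI and Ag2O etherifies the α-ketol under essentially neutral conditions and so avoids enolate formation, α-ketol rearrangement and epimerisation at C5.

**Compound list**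

1 | 3,4,5-trimethoxybenzaldehyde | COc1cc(C=O)cc(OC)c1OC | starting material
2 | (E)-crotylboronic acid pinacol ester | C/C=C/CB1OC(C)(C)C(C)(C)O1 | starting material
3 | 2-{[(1R,2R)-2-methyl-1-(3,4,5-trimethoxyphenyl)but-3-en-1-yl]oxy}-4,4,5,5-tetramethyl-1,3,2-dioxaborolane (borate ester) | CC1(C)OB(O[C@@H](c2cc(OC)c(OC)c(OC)c2)[C@@H](C=C)C)OC1(C)C | intermediate
4 | (1R,2R)-2-methyl-1-(3,4,5-trimethoxyphenyl)but-3-en-1-ol | O[C@@H](c1cc(OC)c(OC)c(OC)c1)[C@@H](C=C)C | intermediate
5 | (1R,2R)-4-(9-borabicyclo[3.3.1]nonan-9-yl)-2-methyl-1-(3,4,5-trimethoxyphenyl)butan-1-ol (alkylborane) | O[C@@H](c1cc(OC)c(OC)c(OC)c1)[C@@H](CCB1C2CCCC1CCC2)C | intermediate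
6 | (1R,2R)-2-methyl-1-(3,4,5-trimethoxyphenyl)butane-1,4-diol | O[C@@H](c1cc(OC)c(OC)c(OC)c1)[C@@H](CCO)C | intermediate
7 | (4R,5R)-4-methyl-5-(3,4,5-trimethoxyphenyl)oxolan-2-ol (lactol, anomeric mixture) | O1[C@@H](c2cc(OC)c(OC)c(OC)c2)[C@@H](CC1O)C | intermediate
8 | (4R,5R)-4-methyl-5-(3,4,5-trimethoxyphenyl)oxolan-2-one | O1[C@@H](c2cc(OC)c(OC)c(OC)c2)[C@@H](CC1=O)C | intermediate
9 | allyl bromide | C=CCBr | starting material
10 | lithium (4R,5R)-4-methyl-5-(3,4,5-trimethoxyphenyl)-4,5-dihydrofuran-2-olate (lithium enolate) | O1[C@@H](c2cc(OC)c(OC)c(OC)c2)[C@@H](C=C1[O-])C.[Li+] | intermediate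
11 | (3R,4R,5R)-4-methyl-3-(prop-2-en-1-yl)-5-(3,4,5-trimethoxyphenyl)oxolan-2-one | O1[C@@H](c2cc(OC)c(OC)c(OC)c2)[C@H](C)[C@@H](CC=C)C1=O | intermediate
12 | (2R,3R,4R)-3-methyl-5-methylidene-4-(prop-2-en-1-yl)-2-(3,4,5-trimethoxyphenyl)oxolane | O1[C@@H](c2cc(OC)c(OC)c(OC)c2)[C@H](C)[C@@H](CC=C)C1=C | intermediate
13 | N-{(E)-2-[(3R,4R,5R)-4-methyl-3-(prop-2-en-1-yl)-5-(3,4,5-trimethoxyphenyl)oxolan-2-ylidene]ethylidene}-N-methylmethanaminium dichlorophosphate (iminium salt) | C[N+](C)=C/C=C1/O[C@@H](c2cc(OC)c(OC)c(OC)c2)[C@H](C)[C@H]1CC=C.[O-]P(=O)(Cl)Cl | intermediate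
14 | (2E)-2-[(3R,4R,5R)-4-methyl-3-(prop-2-en-1-yl)-5-(3,4,5-trimethoxyphenyl)oxolan-2-ylidene]acetaldehyde (the double-bond geometry is lost in step 7) | O=C/C=C1/O[C@@H](c2cc(OC)c(OC)c(OC)c2)[C@H](C)[C@H]1CC=C | intermediate
15 | (2R,3R)-5-[(E)-2-(tert-butyldimethylsilyloxy)ethenyl]-3-methyl-4-(prop-2-en-1-yl)-2-(3,4,5-trimethoxyphenyl)-2,3-dihydrofuran | C=CCC1=C(/C=C/O[Si](C)(C)C(C)(C)C)O[C@@H](c2cc(OC)c(OC)c(OC)c2)[C@@H]1C | intermediate
16 | phenyl vinyl sulfone | C=CS(=O)(=O)c1ccccc1 | starting material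
17 | (2R,3R,3aR,5R,6S)-6-(tert-butyldimethylsilyloxy)-3-methyl-5-(phenylsulfonyl)-3a-(prop-2-en-1-yl)-2-(3,4,5-trimethoxyphenyl)-2,3,3a,4,5,6-hexahydro-1-benzofuran | C=CC[C@]12C[C@@H](S(=O)(=O)c3ccccc3)[C@@H](O[Si](C)(C)C(C)(C)C)C=C1O[C@@H](c1cc(OC)c(OC)c(OC)c1)[C@@H]2C | intermediate
18 | (2R,3R,3aR,5R,6S)-3-methyl-5-(phenylsulfonyl)-3a-(prop-2-en-1-yl)-2-(3,4,5-trimethoxyphenyl)-2,3,3a,4,5,6-hexahydro-1-benzofuran-6-ol | C=CC[C@]12C[C@@H](S(=O)(=O)c3ccccc3)[C@@H](O)C=C1O[C@@H](c1cc(OC)c(OC)c(OC)c1)[C@@H]2C | intermediate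
19 | (2R,3R,3aR,5R)-3-methyl-5-(phenylsulfonyl)-3a-(prop-2-en-1-yl)-2-(3,4,5-trimethoxyphenyl)-3,3a,4,5-tetrahydro-1-benzofuran-6(2H)-one | C=CC[C@]12C[C@@H](S(=O)(=O)c3ccccc3)C(=O)C=C1O[C@@H](c1cc(OC)c(OC)c(OC)c1)[C@@H]2C | intermediate
20 | diiodosamarium enolate of 21 (trivalent samarium on the C6 oxygen, C5=C6 double bond) | C=CC[C@]12CC=C(O[Sm](I)I)C=C1O[C@@H](c1cc(OC)c(OC)c(OC)c1)[C@@H]2C | intermediate
21 | (2R,3R,3aS)-3-methyl-3a-(prop-2-en-1-yl)-2-(3,4,5-trimethoxyphenyl)-3,3a,4,5-tetrahydro-1-benzofuran-6(2H)-one | C=CC[C@]12CCC(=O)C=C1O[C@@H](c1cc(OC)c(OC)c(OC)c1)[C@@H]2C | intermediate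
22 | potassium enolate of 21 (C5=C6 double bond) | C=CC[C@]12CC=C([O-])C=C1O[C@@H](c1cc(OC)c(OC)c(OC)c1)[C@@H]2C.[K+] | intermediate
23 | (2R,3R,3aR,5R)-5-hydroxy-3-methyl-3a-(prop-2-en-1-yl)-2-(3,4,5-trimethoxyphenyl)-3,3a,4,5-tetrahydro-1-benzofuran-6(2H)-one | C=CC[C@]12C[C@@H](O)C(=O)C=C1O[C@@H](c1cc(OC)c(OC)c(OC)c1)[C@@H]2C | intermediate
24 | (2R,3R,3aR,5R)-5-methoxy-3-methyl-3a-(prop-2-en-1-yl)-2-(3,4,5-trimethoxyphenyl)-3,3a,4,5-tetrahydro-1-benzofuran-6(2H)-one | C=CC[C@]12C[C@@H](OC)C(=O)C=C1O[C@@H](c1cc(OC)c(OC)c(OC)c1)[C@@H]2C | target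

**Step count**

Total: 13 steps. Longest linear sequence: 13 steps, from 3,4,5-trimethoxybenzaldehyde 1.

**Steps most likely to fail**

Step 8. The cycloaddition may be too slow at the fully substituted C3a terminus, because the inward allyl group disfavours the s-cis diene; a [1,5]-hydrogen shift or hydrolysis of the diene could then compete. Facial discrimination by the C3 methyl group may also be incomplete at 105 °C. The fallback sets out from diene 15 and uses ethynyl phenyl sulfone (C#CS(=O)(=O)c1ccccc1), a linear and much more reactive dienophile, in toluene at 25–40 °C. The same two bonds form, and the product should be the cyclohexa-1,4-diene adduct F1. Buffered Bu4NF then gives the dienol F2, and Dess–Martin oxidation gives the 5-sulfonyl cross-conjugated dienone F3. Conjugate reduction of its doubly activated C4=C5 bond with LiBH(s-Bu)3 (THF, −78 °C) brings the route back at β-keto sulfone 19.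

Step 6. Acid released during the formylation may isomerise the exocyclic enol ether to its endocyclic isomer, or hydrate it, before C-formylation takes place. The fallback sets out from lactone 11 and bypasses enol ether 12. Addition of LiCH2CN (THF, −78 °C) gives the β-keto nitrile F4, which is in equilibrium with its cyclic hemiketal. Cyclodehydration (TsOH cat., toluene, 4 Å molecular sieves) gives the alkylidene nitrile F5. Reduction with i-Bu2AlH (toluene, −78 °C) and mild hydrolysis of the aldimine brings the route back at enal 14.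

Step 12. Hydroxylation may occur partly on the face syn to the allyl group, or the enolate may add to the sulfonimine by-product. The fallback sets out from ketone 21 and does not discard the material hydroxylated on the wrong face, the 5-epimeric ketol F6. Mitsunobu reaction with 4-nitrobenzoic acid (PPh3, DIAD, THF, 0 °C) inverts C5 by SN2 displacement and gives the (5R) 4-nitrobenzoate F7. Brief methanolysis (K2CO3, MeOH, 0 °C) brings the route back at ketol 23.

**Further compounds**

F1 | step 8 | tert-butyl-dimethyl-{[(2R,3R,3aS,6S)-3-methyl-5-(phenylsulfonyl)-3a-(prop-2-en-1-yl)-2-(3,4,5-trimethoxyphenyl)-2,3,3a,6-tetrahydro-1-benzofuran-6-yl]oxy}silane | C=CC[C@]12C=C(S(=O)(=O)c3ccccc3)[C@@H](O[Si](C)(C)C(C)(C)C)C=C1O[C@@H](c1cc(OC)c(OC)c(OC)c1)[C@@H]2C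
F2 | step 8 | (2R,3R,3aS,6S)-3-methyl-5-(phenylsulfonyl)-3a-(prop-2-en-1-yl)-2-(3,4,5-trimethoxyphenyl)-2,3,3a,6-tetrahydro-1-benzofuran-6-ol | C=CC[C@]12C=C(S(=O)(=O)c3ccccc3)[C@@H](O)C=C1O[C@@H](c1cc(OC)c(OC)c(OC)c1)[C@@H]2C
F3 | step 8 | (2R,3R,3aS)-3-methyl-5-(phenylsulfonyl)-3a-(prop-2-en-1-yl)-2-(3,4,5-trimethoxyphenyl)-3,3a-dihydro-1-benzofuran-6(2H)-one | C=CC[C@]12C=C(S(=O)(=O)c3ccccc3)C(=O)C=C1O[C@@H](c1cc(OC)c(OC)c(OC)c1)[C@@H]2C
F4 | step 6 | (4R,5R,6R)-6-hydroxy-5-methyl-3-oxo-4-(prop-2-en-1-yl)-6-(3,4,5-trimethoxyphenyl)hexanenitrile | O[C@@H](c1cc(OC)c(OC)c(OC)c1)[C@H](C)[C@@H](CC=C)C(=O)CC#N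
F5 | step 6 | (2E)-2-[(3R,4R,5R)-4-methyl-3-(prop-2-en-1-yl)-5-(3,4,5-trimethoxyphenyl)oxolan-2-ylidene]acetonitrile | N#C/C=C1/O[C@@H](c2cc(OC)c(OC)c(OC)c2)[C@H](C)[C@H]1CC=C
F6 | step 12 | (2R,3R,3aR,5S)-5-hydroxy-3-methyl-3a-(prop-2-en-1-yl)-2-(3,4,5-trimethoxyphenyl)-3,3a,4,5-tetrahydro-1-benzofuran-6(2H)-one | C=CC[C@]12C[C@H](O)C(=O)C=C1O[C@@H](c1cc(OC)c(OC)c(OC)c1)[C@@H]2C
F7 | step 12 | (2R,3R,3aR,5R)-3-methyl-6-oxo-3a-(prop-2-en-1-yl)-2-(3,4,5-trimethoxyphenyl)-2,3,3a,4,5,6-hexahydro-1-benzofuran-5-yl 4-nitrobenzoate | C=CC[C@]12C[C@@H](OC(=O)c3ccc(cc3)[N+](=O)[O-])C(=O)C=C1O[C@@H](c1cc(OC)c(OC)c(OC)c1)[C@@H]2C
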